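**Retrosynthetic overview**
- C2–O: the acetate is made last from the racemic C2 carbinol by an enantioselective O-acetylation with in situ racemisation, so one step sets C2 and installs OAc.
- C2–C3: the carbinol comes from an (E)-alkenyl iodide and 3-furylacetaldehyde (Nozaki–Hiyama–Kishi).
- C5–C6: the alkenyl iodide comes from a (1E,3E)-dienylzirconocene (hydrozirconation of a furyl enyne) and (E)-3-bromo-1-iodo-2-methylpropene (from propargyl alcohol by syn-carboalumination).
- C10–C11: the furyl enyne comes from 3-furylmethyl Grignard and (E)-5-chloro-3-methylpent-3-en-1-yne (from the commercial E-enynol).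
- No ring is formed: both furans are bought intact, and the three E-alkenes come from one E building block and two syn additions.

Assumption: the four starting materials, Schwartz reagent, the Ru complex and HyperBTM are bought; acetyl isopropyl carbonate is made beforehand from isopropyl chloroformate and acetic acid/Et3N and is not counted as a step; metal alkoxides that are only the salt of a step's product before aqueous work-up are not numbered.

**Route**

Step 1
Reactants: 1 furan-3-ylmethanol
Product: 2 3-(chloromethyl)furan
Conditions: SOCl2 (1.1 equiv), pyridine (1.1 equiv), Et2O, 0 °C, 1 h; used at once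
Reagents that add atoms: thionyl chloride, O=S(Cl)Cl
Why: Chlorodehydroxylation of a primary furylmethyl alcohol through its chlorosulfite, with pyridine trapping HCl so the acid-sensitive furan survives; no stereo element is involved.

Step 2
Reactants: 3 (2E)-3-methylpent-2-en-4-yn-1-ol
Product: 4 (3E)-5-chloro-3-methylpent-3-en-1-yne
Conditions: NCS (1.2 equiv), Me2S (1.3 equiv), CH2Cl2, −20 → 0 °C
Reagents that add atoms: N-chlorosuccinimide, O=C1CCC(=O)N1Cl
Why: Corey–Kim allylic chlorination is an SN2 displacement on the alkoxysulfonium salt, so there is no allylic transposition and the E geometry of the enyne is kept.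

Step 3
Reactants: 2 3-(chloromethyl)furan; 4 (3E)-5-chloro-3-methylpent-3-en-1-yne
Product: 8 3-[(3E)-4-methylhex-3-en-5-yn-1-yl]furan, via 3-furylmethylmagnesium chloride 5 (not isolated), via chloroenyne magnesium acetylide 6 (not isolated), via coupled enyne magnesium acetylide 7 (not isolated)
Conditions: (a) 2, Mg, THF, 0 °C; (b) 4, i-PrMgCl·LiCl (1.0 equiv), THF, −20 °C; (c) Li2CuCl4 (5 mol%), then the Grignard from (a) (1.3 equiv), −20 → 0 °C; H2O
Reagents that add atoms: none
Why: Copper-catalysed Grignard–allylic chloride cross-coupling (Kochi type), in which the ambident 3-furylmethyl Grignard couples through its CH2 at the primary carbon of the allylic chloride, while prior magnesiation of the alkyne removes the acidic proton and disfavours 1,5-attack, so the E-alkene is carried through unchanged.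

Step 4
Reactants: 9 prop-2-yn-1-ol
Product: 11 (2E)-3-iodo-2-methylprop-2-en-1-ol, via alkenylalane 10 (not isolated)
Conditions: AlMe3 (3 equiv), Cp2ZrCl2 (25 mol%), CH2Cl2, 0 °C → rt, 16 h; then I2 (1.3 equiv), THF, −30 → 0 °C; aqueous work-up
Reagents that add atoms: trimethylaluminium, C[Al](C)C; iodine, II
Why: Negishi zirconium-catalysed carboalumination adds Me and Al syn across the alkyne with Al on the terminal carbon, and iodinolysis with retention gives only the E-iodide (I cis to Me), which becomes the 3E alkene of the target.

Step 5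
Reactants: 11 (2E)-3-iodo-2-methylprop-2-en-1-ol
Product: 12 (1E)-3-bromo-1-iodo-2-methylprop-1-ene
Conditions: PBr3 (0.4 equiv), Et2O, 0 °C, 1 h
Reagents that add atoms: phosphorus tribromide, BrP(Br)Br
Why: SN2 bromodehydroxylation of a primary allylic alcohol through its phosphite ester; the vinyl iodide is inert and its geometry is untouched.

Step 6
Reactants: 8 3-[(3E)-4-methylhex-3-en-5-yn-1-yl]furan; 12 (1E)-3-bromo-1-iodo-2-methylprop-1-ene
Product: 14 3-[(3E,5E,8E)-9-iodo-4,8-dimethylnona-3,5,8-trien-1-yl]furan, via dienylzirconocene chloride 13 (not isolated)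
Conditions: 8, Cp2Zr(H)Cl (1.15 equiv), THF, rt, 30 min; then 12 (1.0 equiv), CuCl (10 mol%), 0 °C → rt
Reagents that add atoms: none
Why: Schwartz hydrozirconation adds Zr–H syn and anti-Markovnikov to the terminal alkyne only, giving the 1E,3E-dienylzirconocene, and copper-catalysed Zr→Cu transmetalation/allylation at the CH2Br carbon forms the skipped C5–C6 bond with retention of all alkene geometries while the vinyl iodide stays intact.

Step 7
Reactants: 15 2-(furan-3-yl)ethan-1-ol
Product: 16 2-(furan-3-yl)acetaldehyde
Conditions: IBX (1.3 equiv), DMSO, rt, 2 h; extracted into Et2O and used the same day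
Reagents that add atoms: none
Why: IBX (hypervalent iodine) oxidation stops at the aldehyde under neutral conditions, which limits enolisation and self-aldol of the sensitive arylacetaldehyde.

Step 8
Reactants: 14 3-[(3E,5E,8E)-9-iodo-4,8-dimethylnona-3,5,8-trien-1-yl]furan; 16 2-(furan-3-yl)acetaldehyde
Product: 18 rac-(3E,6E,8E)-1,11-di(furan-3-yl)-4,8-dimethylundeca-3,6,8-trien-2-ol, via alkenylchromium(III) dichloride 17 (not isolated)
Conditions: CrCl2 (4 equiv), NiCl2 (2 mol%), 16 (2 equiv), DMSO–THF, rt, 12 h; H2O
Reagents that add atoms: none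
Why: Nozaki–Hiyama–Kishi coupling, in which Ni inserts into the C–I bond with retention and the non-basic alkenylchromium(III) adds to the enolisable aldehyde; C2 is formed as a racemate on purpose because the next step is dynamic.

Step 9
Reactants: 18 rac-(3E,6E,8E)-1,11-di(furan-3-yl)-4,8-dimethylundeca-3,6,8-trien-2-ol
Product: 19 (2S,3E,6E,8E)-1,11-di(furan-3-yl)-4,8-dimethylundeca-3,6,8-trien-2-yl acetate (CNP0230518.1)
Conditions: Ru(CO)2Cl(η5-C5Ph5) (5 mol%), KOt-Bu (5 mol%), isothiourea HyperBTM (5 mol%; the enantiomer that acylates (S)-18, fixed beforehand by a Ru-free test resolution with chiral HPLC/Mosher analysis), acetyl isopropyl carbonate (1.5 equiv), toluene, 25 °C, Ar, 24–48 h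
Reagents that add atoms: acetyl isopropyl carbonate (acetic isopropyl carbonic anhydride), CC(=O)OC(=O)OC(C)C
Why: Proposed new method: a non-enzymatic dynamic kinetic acetylation in which the isothiourea is N-acetylated by the mixed carbonate and passes acetyl (the stereo-determining C–O bond formation) much faster to (S)-18, whose alkenyl π-face stacks on the acyl-isothiouronium cation while the furylmethyl arm points away, as the Ru alkoxide/hydride cycle (β-hydride elimination to a Ru-bound enone and re-addition, with no allyl cation so the 3E alkene is kept, and with a β,β-disubstituted enone that resists 1,4-hydride delivery) keeps racemising the slow (R)-alcohol, so all material funnels to the (S)-acetate with CO2 and i-PrOH as the only by-products; the closest known reactions are the Ru/planar-chiral DMAP dynamic kinetic resolution of aryl alkyl carbinols with acyl carbonates, isothiourea-catalysed kinetic resolution of allylic alcohols and Ru/lipase dynamic kinetic resolution of allylic methyl carbinols, and the new elements are the isothiourea/Ru pairing and an allylic carbinol with two large substituents.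

**Compound list**
1 | furan-3-ylmethanol | OCc1ccoc1 | starting material
2 | 3-(chloromethyl)furan | ClCc1ccoc1 | intermediate
3 | (2E)-3-methylpent-2-en-4-yn-1-ol | C#C/C(C)=C/CO | starting material
4 | (3E)-5-chloro-3-methylpent-3-en-1-yne | C#C/C(C)=C/CCl | intermediate
5 | (furan-3-ylmethyl)magnesium chloride (formed in the flask) | Cl[Mg]Cc1ccoc1 | intermediate
6 | [(3E)-5-chloro-3-methylpent-3-en-1-yn-1-yl]magnesium chloride (formed in the flask) | Cl[Mg]C#C/C(C)=C/CCl | intermediate
7 | [(3E)-6-(furan-3-yl)-3-methylhex-3-en-1-yn-1-yl]magnesium chloride (formed in the flask) | Cl[Mg]C#C/C(C)=C/CCc1ccoc1 | intermediate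
8 | 3-[(3E)-4-methylhex-3-en-5-yn-1-yl]furan | C#C/C(C)=C/CCc1ccoc1 | intermediate
9 | prop-2-yn-1-ol | C#CCO | starting material
10 | dimethyl[(1E)-3-(dimethylalumanyloxy)-2-methylprop-1-en-1-yl]alumane (formed in the flask) | C[Al](C)/C=C(\C)CO[Al](C)C | intermediate
11 | (2E)-3-iodo-2-methylprop-2-en-1-ol | I/C=C(\C)CO | intermediate
12 | (1E)-3-bromo-1-iodo-2-methylprop-1-ene | I/C=C(\C)CBr | intermediate
13 | chlorobis(cyclopentadienyl)[(1E,3E)-6-(furan-3-yl)-3-methylhexa-1,3-dien-1-yl]zirconium (formed in the flask; Cp drawn σ-bonded) | Cl[Zr](C1C=CC=C1)(C1C=CC=C1)/C=C/C(C)=C/CCc1ccoc1 | intermediate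
14 | 3-[(3E,5E,8E)-9-iodo-4,8-dimethylnona-3,5,8-trien-1-yl]furan | I/C=C(\C)C/C=C/C(C)=C/CCc1ccoc1 | intermediate
15 | 2-(furan-3-yl)ethan-1-ol | OCCc1ccoc1 | starting material
16 | 2-(furan-3-yl)acetaldehyde | O=CCc1ccoc1 | intermediate
17 | dichloro[(1E,4E,6E)-9-(furan-3-yl)-2,6-dimethylnona-1,4,6-trien-1-yl]chromium(III) (formed in the flask) | Cl[Cr](Cl)/C=C(\C)C/C=C/C(C)=C/CCc1ccoc1 | intermediate
18 | rac-(3E,6E,8E)-1,11-di(furan-3-yl)-4,8-dimethylundeca-3,6,8-trien-2-ol (racemic at C2) | OC(/C=C(\C)C/C=C/C(C)=C/CCc1ccoc1)Cc1ccoc1 | intermediate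
19 | (2S,3E,6E,8E)-1,11-di(furan-3-yl)-4,8-dimethylundeca-3,6,8-trien-2-yl acetate | CC(=O)O[C@H](/C=C(\C)C/C=C/C(C)=C/CCc1ccoc1)Cc1ccoc1 | target

**Step count and risks**
Total steps: 9. Longest linear sequence: 5 (for example 1 → 2 → 8 → 14 → 18 → 19).

Three steps most likely to fail:

Step 3 (coupling of the ambident furylmethyl Grignard with the metalated enynyl chloride). The risks are attack through furan C2, SN2' or 1,5-substitution, and acetylide self-coupling. The fallback sets out from 2 (as its Grignard 5) and comes back at 8. The Grignard is coupled with prenyl chloride (Li2CuCl4 cat., THF, 0 °C), an electrophile with no acidic or conjugated site, to give perillene F1. SeO2 (cat.)/t-BuOOH followed by MnO2 oxidises the E-methyl group to the (E)-enal F2. Ohira–Bestmann homologation (dimethyl (1-diazo-2-oxopropyl)phosphonate, K2CO3, MeOH) converts CHO into the terminal alkyne and returns 8. Steps 2 and 3 are replaced by three steps.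

Step 8 (NHK addition to the labile aldehyde 16). The risk is aldol reaction, enolisation or polymerisation of 16 before it is trapped. The fallback sets out from 14 and comes back at 18. Iodine–lithium exchange (t-BuLi, 2 equiv, Et2O, −78 °C) gives the alkenyllithium F4. It is acylated by the stable Weinreb amide F3 (from commercial 2-(furan-3-yl)acetic acid, CDI, MeNHOMe·HCl) to give the trienone F5. Luche reduction (NaBH4, CeCl3·7H2O, MeOH, −40 °C) then gives 18. F5 must be kept away from base because its C5 hydrogens are doubly activated.

Step 9 (the proposed dynamic kinetic acetylation). It can fail through poor enantiorecognition of a carbinol with two large groups, Ru-mediated redox isomerisation, or loss of the mixed carbonate to i-PrOH. The fallback uses known chemistry, sets out from 18 and comes back at 19. Buffered Dess–Martin oxidation gives the trienone F5 (the same compound as in the fallback for step 8, which can be used directly if that fallback is in play). Corey–Bakshi–Shibata reduction with (R)-Me-CBS/catecholborane in toluene at −78 °C gives the (S)-alcohol F6; the sense is predicted with the alkenyl group as the large substituent and should be confirmed by Mosher analysis. Ac2O/pyridine/DMAP acetylates F6 with retention to 19. This adds two steps.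

Further compounds
F1 | step 3 | perillene (3-(4-methylpent-3-en-1-yl)furan) | CC(C)=CCCc1ccoc1
F2 | step 3 | (2E)-5-(furan-3-yl)-2-methylpent-2-enal | O=C/C(C)=C/CCc1ccoc1
F3 | step 8 | 2-(furan-3-yl)-N-methoxy-N-methylacetamide | CON(C)C(=O)Cc1ccoc1
F4 | step 8 | [(1E,4E,6E)-9-(furan-3-yl)-2,6-dimethylnona-1,4,6-trien-1-yl]lithium | [Li]/C=C(\C)C/C=C/C(C)=C/CCc1ccoc1
F5 | step 8 | (3E,6E,8E)-1,11-di(furan-3-yl)-4,8-dimethylundeca-3,6,8-trien-2-one | O=C(/C=C(\C)C/C=C/C(C)=C/CCc1ccoc1)Cc1ccoc1
F6 | step 9 | (2S,3E,6E,8E)-1,11-di(furan-3-yl)-4,8-dimethylundeca-3,6,8-trien-2-ol | O[C@H](/C=C(\C)C/C=C/C(C)=C/CCc1ccoc1)Cc1ccoc1
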